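**Retrosynthetic overview**
1. Target 18 ⇐ O-TIPS ether 17 ⇐ primary tosylate 16 ⇐ alcohol 15 (the C9 methyl comes from CH2OH by hydride displacement) ⇐ imide 14 by reductive removal of the auxiliary.
2. 14 ⇐ syn-aldol adduct 13 by removal of the benzylic hydroxyl (ionic hydrogenation).
3. Key C7–C8 bond: Evans boron aldol between aryloxyacetyl imide 8, which already carries the complete aryl ether, and O-TIPS-vanillin 10. The (R)-benzyloxazolidinone sets the only stereocentre.
4. 8 ⇐ 4-allyl-2,6-dimethoxyphenol 1 + ethyl bromoacetate 2 + auxiliary 6; 10 ⇐ vanillin 9.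
5. No ring is formed: both arenes are bought, and the oxazolidinone ring is a temporary auxiliary that is cleaved off.

Assumption: short-lived mechanistic species (the benzylic cation in step 6, the hemiaminal/aldehyde stages in step 7) are not counted as compounds; discrete in-flask species (carboxylate salt, mixed anhydride, boron enolate, boron aldolate) are numbered.

**Route**

Step 1
Reactants: 1 4-allyl-2,6-dimethoxyphenol (methoxyeugenol); 2 ethyl bromoacetate
Product: 3 ethyl 2-(4-allyl-2,6-dimethoxyphenoxy)acetate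
Conditions: K2CO3, acetone, reflux
Reagents that add atoms: none
Why: Williamson ether synthesis, an SN2 O-alkylation of the phenoxide by a highly reactive α-bromo ester that tolerates the two ortho methoxy groups.

Step 2
Reactants: 3 ethyl 2-(4-allyl-2,6-dimethoxyphenoxy)acetate
Product: 5 2-(4-allyl-2,6-dimethoxyphenoxy)acetic acid, via lithium carboxylate 4 (not isolated)
Conditions: LiOH·H2O, THF/H2O, rt; then 1 M HCl
Reagents that add atoms: lithium hydroxide [Li+].[OH-]
Why: Ester saponification (BAc2) of an unhindered ethyl ester, with nothing else in the molecule sensitive to aqueous base.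

Step 3
Reactants: 5 2-(4-allyl-2,6-dimethoxyphenoxy)acetic acid; 6 (R)-4-benzyl-1,3-oxazolidin-2-one
Product: 8 (4R)-3-[2-(4-allyl-2,6-dimethoxyphenoxy)acetyl]-4-benzyl-1,3-oxazolidin-2-one, via mixed pivalic anhydride 7 (not isolated)
Conditions: PivCl, Et3N, THF, −20 °C; then LiCl, 6, −20 °C → rt
Reagents that add atoms: none
Why: N-acylation of the oxazolidinone through a mixed pivalic anhydride, which is attacked at its less hindered aryloxyacetyl carbonyl.

Step 4
Reactants: 9 vanillin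
Product: 10 3-methoxy-4-(triisopropylsilyloxy)benzaldehyde
Conditions: TIPSCl, imidazole, DMF, rt
Reagents that add atoms: triisopropylsilyl chloride CC(C)[Si](Cl)(C(C)C)C(C)C
Why: Imidazole-promoted O-silylation of the phenol gives a bulky aryl silyl ether that survives Lewis acid, TFA and hydride and is later removed with fluoride without touching the allyl group.

Step 5
Reactants: 8 (4R)-3-[2-(4-allyl-2,6-dimethoxyphenoxy)acetyl]-4-benzyl-1,3-oxazolidin-2-one; 10 3-methoxy-4-(triisopropylsilyloxy)benzaldehyde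
Product: 13 (4R)-3-[(2R,3S)-2-(4-allyl-2,6-dimethoxyphenoxy)-3-hydroxy-3-(3-methoxy-4-triisopropylsilyloxyphenyl)propanoyl]-4-benzyl-1,3-oxazolidin-2-one, via (Z)-dibutylboron enolate 11 (not isolated), via dibutylboron aldolate 12 (not isolated)
Conditions: Bu2BOTf, Et3N, CH2Cl2, 0 °C; then 10, −78 → 0 °C; pH 7 buffer/MeOH, 30% H2O2, 0 °C
Reagents that add atoms: none
Why: Evans syn boron aldol, in which the Z-boron enolate reacts through a closed Zimmerman–Traxler chair on the face away from the auxiliary benzyl group, so the (R)-auxiliary fixes C2 as R (this carbon becomes the (S)-centre of the target once the carbonyl carbon is turned into CH3) and the carbinol carbon as S (syn), the latter being erased in step 6.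

Step 6
Reactants: 13 the syn-aldol adduct
Product: 14 (4R)-3-[(2R)-2-(4-allyl-2,6-dimethoxyphenoxy)-3-(3-methoxy-4-triisopropylsilyloxyphenyl)propanoyl]-4-benzyl-1,3-oxazolidin-2-one
Conditions: Et3SiH (5 equiv), TFA (15 equiv), CH2Cl2, 0 °C → rt
Reagents that add atoms: none
Why: Ionic hydrogenation (Kursanov–Parnes), in which TFA ionises the benzylic alcohol to a cation stabilised by the para-silyloxy group and Et3SiH delivers hydride, while the unconjugated terminal alkene, the aryl TIPS ether and the C2 stereocentre (not part of the cation, ortho positions of the neighbouring aryl ether blocked) are left untouched.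

Step 7
Reactants: 14 the deoxygenated imide
Product: 15 (2R)-2-(4-allyl-2,6-dimethoxyphenoxy)-3-(3-methoxy-4-triisopropylsilyloxyphenyl)propan-1-ol
Conditions: LiBH4, MeOH (1.1 equiv), THF, 0 °C
Reagents that add atoms: none
Why: Reductive cleavage of the N-acyloxazolidinone by hydride attack at the exocyclic carbonyl under non-basic conditions, so the α-stereocentre is not epimerised, the methanol-modified borohydride does not hydroborate the allyl group, and the auxiliary is recovered.

Step 8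
Reactants: 15 the primary alcohol
Product: 16 (2R)-2-(4-allyl-2,6-dimethoxyphenoxy)-3-(3-methoxy-4-triisopropylsilyloxyphenyl)propyl 4-methylbenzenesulfonate
Conditions: TsCl, Et3N, DMAP (cat.), CH2Cl2, 0 °C → rt
Reagents that add atoms: p-toluenesulfonyl chloride Cc1ccc(S(=O)(=O)Cl)cc1
Why: Sulfonylation of the only free hydroxyl (the phenol is silylated) turns it into a leaving group without touching the stereocentre.

Step 9
Reactants: 16 the primary tosylate
Product: 17 5-allyl-1,3-dimethoxy-2-{[(2S)-1-(3-methoxy-4-triisopropylsilyloxyphenyl)propan-2-yl]oxy}benzene (O-TIPS ether of the target)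
Conditions: LiEt3BH (3 equiv), THF, 0 °C → rt; aq. NH4Cl
Reagents that add atoms: none
Why: SN2 hydride displacement of a primary tosylate by Super-Hydride converts CH2OTs into CH3 without involving the stereocentre, whose descriptor changes from R to S only because the CIP priorities change.

Step 10
Reactants: 17 the O-TIPS ether of the target
Product: 18 4-[(2S)-2-(4-allyl-2,6-dimethoxyphenoxy)propyl]-2-methoxyphenol (target)
Conditions: TBAF, AcOH (1:1), THF, 0 °C → rt
Reagents that add atoms: none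
Why: Fluoride-mediated desilylation of the aryl silyl ether (strong Si–F bond, phenoxide leaving group) under buffered conditions that leave the allyl group, the methyl ethers and the alkyl aryl ether untouched.

**Compound list**
1 | 4-allyl-2,6-dimethoxyphenol | C=CCc1cc(OC)c(O)c(OC)c1 | starting material
2 | ethyl bromoacetate | CCOC(=O)CBr | starting material
3 | ethyl 2-(4-allyl-2,6-dimethoxyphenoxy)acetate | C=CCc1cc(OC)c(OCC(=O)OCC)c(OC)c1 | intermediate
4 | lithium 2-(4-allyl-2,6-dimethoxyphenoxy)acetate | C=CCc1cc(OC)c(OCC(=O)[O-])c(OC)c1.[Li+] | intermediate (not isolated)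
5 | 2-(4-allyl-2,6-dimethoxyphenoxy)acetic acid | C=CCc1cc(OC)c(OCC(=O)O)c(OC)c1 | intermediate
6 | (R)-4-benzyl-1,3-oxazolidin-2-one | O=C1N[C@H](Cc2ccccc2)CO1 | starting material
7 | 2-(4-allyl-2,6-dimethoxyphenoxy)acetic pivalic anhydride | C=CCc1cc(OC)c(OCC(=O)OC(=O)C(C)(C)C)c(OC)c1 | intermediate (not isolated)
8 | (4R)-3-[2-(4-allyl-2,6-dimethoxyphenoxy)acetyl]-4-benzyl-1,3-oxazolidin-2-one | C=CCc1cc(OC)c(OCC(=O)N2C(=O)OC[C@H]2Cc3ccccc3)c(OC)c1 | intermediate
9 | vanillin (4-hydroxy-3-methoxybenzaldehyde) | COc1cc(C=O)ccc1O | starting material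
10 | 3-methoxy-4-(triisopropylsilyloxy)benzaldehyde | COc1cc(C=O)ccc1O[Si](C(C)C)(C(C)C)C(C)C | intermediate
11 | (Z)-O-dibutylboryl enolate of 8 (O–B and aryloxy cis) | C=CCc1cc(OC)c(O/C=C(\OB(CCCC)CCCC)N2C(=O)OC[C@H]2Cc3ccccc3)c(OC)c1 | intermediate (not isolated)
12 | O-dibutylboryl aldolate of 13 | C=CCc1cc(OC)c(O[C@@H](C(=O)N2C(=O)OC[C@H]2Cc3ccccc3)[C@@H](OB(CCCC)CCCC)c4ccc(O[Si](C(C)C)(C(C)C)C(C)C)c(OC)c4)c(OC)c1 | intermediate (not isolated)
13 | (4R)-3-[(2R,3S)-2-(4-allyl-2,6-dimethoxyphenoxy)-3-hydroxy-3-(3-methoxy-4-triisopropylsilyloxyphenyl)propanoyl]-4-benzyl-1,3-oxazolidin-2-one | C=CCc1cc(OC)c(O[C@@H](C(=O)N2C(=O)OC[C@H]2Cc3ccccc3)[C@@H](O)c4ccc(O[Si](C(C)C)(C(C)C)C(C)C)c(OC)c4)c(OC)c1 | intermediate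
14 | (4R)-3-[(2R)-2-(4-allyl-2,6-dimethoxyphenoxy)-3-(3-methoxy-4-triisopropylsilyloxyphenyl)propanoyl]-4-benzyl-1,3-oxazolidin-2-one | C=CCc1cc(OC)c(O[C@@H](C(=O)N2C(=O)OC[C@H]2Cc3ccccc3)Cc4ccc(O[Si](C(C)C)(C(C)C)C(C)C)c(OC)c4)c(OC)c1 | intermediate
15 | (2R)-2-(4-allyl-2,6-dimethoxyphenoxy)-3-(3-methoxy-4-triisopropylsilyloxyphenyl)propan-1-ol | C=CCc1cc(OC)c(O[C@@H](CO)Cc2ccc(O[Si](C(C)C)(C(C)C)C(C)C)c(OC)c2)c(OC)c1 | intermediate
16 | (2R)-2-(4-allyl-2,6-dimethoxyphenoxy)-3-(3-methoxy-4-triisopropylsilyloxyphenyl)propyl 4-methylbenzenesulfonate | C=CCc1cc(OC)c(O[C@@H](COS(=O)(=O)c2ccc(C)cc2)Cc3ccc(O[Si](C(C)C)(C(C)C)C(C)C)c(OC)c3)c(OC)c1 | intermediate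
17 | 5-allyl-1,3-dimethoxy-2-{[(2S)-1-(3-methoxy-4-triisopropylsilyloxyphenyl)propan-2-yl]oxy}benzene | C=CCc1cc(OC)c(O[C@@H](C)Cc2ccc(O[Si](C(C)C)(C(C)C)C(C)C)c(OC)c2)c(OC)c1 | intermediate
18 | 4-[(2S)-2-(4-allyl-2,6-dimethoxyphenoxy)propyl]-2-methoxyphenol | C=CCc1cc(OC)c(O[C@@H](C)Cc2ccc(O)c(OC)c2)c(OC)c1 | target

**Totals**
Total step count: 10.
Longest linear sequence: 9 steps (steps 1, 2, 3, 5, 6, 7, 8, 9, 10); step 4 is a one-step side branch.

**Three steps most likely to fail, with fallbacks**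

Step 5 (boron aldol). The two ortho methoxy groups can tie up Bu2BOTf, and the electron-rich aldehyde 10 is a sluggish electrophile. The fallback sets out from acid 5. It is coupled with (R)-4-benzyl-1,3-thiazolidine-2-thione (EDC·HCl, DMAP, CH2Cl2) to give the N-acyl thiazolidinethione F1. Its chlorotitanium enolate (TiCl4, i-Pr2NEt, NMP, CH2Cl2, −78 → 0 °C, Evans-syn mode) is added to 10 to give the syn-aldol thioimide F2, with the same C2 configuration as 13. The benzylic hydroxyl is removed (Et3SiH, TFA, CH2Cl2) to give the deoxygenated thioimide F3, and NaBH4 (THF/EtOH, 0 °C) cleaves the auxiliary, coming back to the route at alcohol 15.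

Step 6 (ionic deoxygenation next to the imide). The electron-withdrawing imide may slow ionisation and favour elimination. The fallback sets out from aldol adduct 13 and moves the deoxygenation to the end. The auxiliary is removed first (LiBH4, MeOH, THF, 0 °C) to give the 1,3-diol F4. The primary hydroxyl is tosylated selectively (TsCl, Et3N, cat. DMAP, CH2Cl2, 0 °C) to give the primary monotosylate F5, and LiEt3BH (THF, 0 °C) converts it into the secondary benzylic alcohol F6. Only then is the benzylic hydroxyl removed from this carbonyl-free, more easily ionised substrate (Et3SiH, TFA, CH2Cl2, −20 °C), coming back to the route at 17.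

Step 9 (hydride displacement of the β-branched tosylate). Attack at sulfur (returning 15) or elimination may compete. The fallback sets out from alcohol 15, which is converted under Appel-type conditions (I2, PPh3, imidazole, CH2Cl2, 0 °C → rt) into the primary iodide F7. This softer, more reactive electrophile is reduced with NaBH4 in DMSO (rt → 50 °C), coming back to the route at 17.

**Further compounds**
F1 | step 5 | (4R)-3-[2-(4-allyl-2,6-dimethoxyphenoxy)acetyl]-4-benzyl-1,3-thiazolidine-2-thione | C=CCc1cc(OC)c(OCC(=O)N2C(=S)SC[C@H]2Cc3ccccc3)c(OC)c1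
F2 | step 5 | (4R)-3-[(2R,3S)-2-(4-allyl-2,6-dimethoxyphenoxy)-3-hydroxy-3-(3-methoxy-4-triisopropylsilyloxyphenyl)propanoyl]-4-benzyl-1,3-thiazolidine-2-thione | C=CCc1cc(OC)c(O[C@@H](C(=O)N2C(=S)SC[C@H]2Cc3ccccc3)[C@@H](O)c4ccc(O[Si](C(C)C)(C(C)C)C(C)C)c(OC)c4)c(OC)c1
F3 | step 5 | (4R)-3-[(2R)-2-(4-allyl-2,6-dimethoxyphenoxy)-3-(3-methoxy-4-triisopropylsilyloxyphenyl)propanoyl]-4-benzyl-1,3-thiazolidine-2-thione | C=CCc1cc(OC)c(O[C@@H](C(=O)N2C(=S)SC[C@H]2Cc3ccccc3)Cc4ccc(O[Si](C(C)C)(C(C)C)C(C)C)c(OC)c4)c(OC)c1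
F4 | step 6 | (1S,2S)-2-(4-allyl-2,6-dimethoxyphenoxy)-1-(3-methoxy-4-triisopropylsilyloxyphenyl)propane-1,3-diol | C=CCc1cc(OC)c(O[C@@H](CO)[C@@H](O)c2ccc(O[Si](C(C)C)(C(C)C)C(C)C)c(OC)c2)c(OC)c1
F5 | step 6 | (2S,3S)-2-(4-allyl-2,6-dimethoxyphenoxy)-3-hydroxy-3-(3-methoxy-4-triisopropylsilyloxyphenyl)propyl 4-methylbenzenesulfonate | C=CCc1cc(OC)c(O[C@@H](COS(=O)(=O)c2ccc(C)cc2)[C@@H](O)c3ccc(O[Si](C(C)C)(C(C)C)C(C)C)c(OC)c3)c(OC)c1
F6 | step 6 | (1S,2S)-2-(4-allyl-2,6-dimethoxyphenoxy)-1-(3-methoxy-4-triisopropylsilyloxyphenyl)propan-1-ol | C=CCc1cc(OC)c(O[C@@H](C)[C@@H](O)c2ccc(O[Si](C(C)C)(C(C)C)C(C)C)c(OC)c2)c(OC)c1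
F7 | step 9 | 5-allyl-2-{[(2R)-1-iodo-3-(3-methoxy-4-triisopropylsilyloxyphenyl)propan-2-yl]oxy}-1,3-dimethoxybenzene | C=CCc1cc(OC)c(O[C@@H](CI)Cc2ccc(O[Si](C(C)C)(C(C)C)C(C)C)c(OC)c2)c(OC)c1
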